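**Plan**

1. Tetralone numbering: C1 (C=O), C2, C3 (CH bearing isopropenyl), C4 (quaternary), C4a–C8a (ring A). The C5/C8 phenols are carried as methyl ethers, isopropenyl as vinyl (then methyl ketone), and the propanoic acid chain as a formyl group on C4.
2. Ring B is then cut at C3–C4 and at C1–C8a. This gives 2-arylpropanal 8 (C4, its methyl, C4a, C8a) and tert-butyl 3-hydroxypent-4-enoate 11 (C1–C2–C3 plus the vinyl group); the arene comes from 1,2,4-trimethoxybenzene by two ortho-lithiations.
3. Enabling feature: C4 is benzylic and, at the aldehyde level, an enamine carbon. C3 is allylic and β to C1, so C1–C3 is a branched allyl electrophile for iridium. C8a is the only free carbon of ring A, ortho to O8 and para to O6, so the C1 carboxyl closes ring B on it.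
4. Forward order: ring A is fully substituted first (steps 1–3), then aldehyde 8 (step 4). Ring B is built in one flask in step 6: iridium/amine allylation forms C3–C4, Friedel–Crafts acylation forms C1–C8a. Chain, isopropenyl and phenols follow (steps 7–12).
5. Stereochemistry: C3 comes from the chiral ligand on iridium and C4 from the cinchona primary amine (independent catalyst control, vinyl cis to methyl). C4 is quaternary, and C3 is handled only under non-basic conditions afterwards.

Key step: step 6

Assumption: the ligand antipode named in step 6 is taken to be the one that gives (3S,4S)-12; each catalyst controls its own centre, so the other antipode is used if the sense at C3 is opposite, and the cinchona pseudo-enantiomer is chosen so that the (4S) centre is formed. The ligand is (R)-4-(5H-dibenzo[b,f]azepin-5-yl)dinaphtho[2,1-d:1',2'-f][1,3,2]dioxaphosphepine.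

**Route**

Step 1
Reactants: 1 1,2,4-trimethoxybenzene
Product: 3 2-(2,3,6-trimethoxyphenyl)propan-2-ol, via aryllithium 2 (not isolated)
Conditions: n-BuLi, THF, 0 °C → rt; acetone, −78 °C → rt; H2O
Reagents that add atoms: acetone CC(C)=O
Why: Directed ortho-metalation removes the hydrogen between the 2- and 4-methoxy groups, the most acidic position, and the aryllithium adds to acetone.

Step 2
Reactants: 3 2-(2,3,6-trimethoxyphenyl)propan-2-ol
Product: 4 2-isopropyl-1,3,4-trimethoxybenzene
Conditions: Et3SiH, CF3CO2H, CH2Cl2, 0 °C → rt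
Reagents that add atoms: none
Why: Ionic hydrogenation: CF3CO2H ionises the tertiary benzylic alcohol to a cation stabilised by two ortho methoxy groups, and Et3SiH reduces it to the isopropyl group.

Step 3
Reactants: 4 2-isopropyl-1,3,4-trimethoxybenzene
Product: 6 1-(4-isopropyl-2,3,5-trimethoxyphenyl)ethan-1-one, via aryllithium 5 (not isolated)
Conditions: n-BuLi, TMEDA, Et2O, 0 °C → rt; MeC(O)N(OMe)Me, −78 → 0 °C; H2O
Reagents that add atoms: N-methoxy-N-methylacetamide CC(=O)N(C)OC
Why: Second directed ortho-metalation: H-5 is ortho to one and meta to two methoxy groups, whereas H-6 is para to the 3-methoxy donor, so lithiation should occur at C5; acylation with the N-methoxy-N-methylamide stops at the ketone through the chelated tetrahedral adduct.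

Step 4
Reactants: 6 1-(4-isopropyl-2,3,5-trimethoxyphenyl)ethan-1-one
Product: 8 2-(4-isopropyl-2,3,5-trimethoxyphenyl)propanal (racemic), via enol ether 7 (not isolated)
Conditions: MeOCH2PPh3Cl, KN(SiMe3)2, THF, 0 °C → rt; then 2 M HCl, THF, rt
Reagents that add atoms: (methoxymethyl)triphenylphosphonium chloride COC[P+](c1ccccc1)(c1ccccc1)c1ccccc1.[Cl-]; water O
Why: Wittig methoxymethylenation of the ketone and acid hydrolysis of the enol ether give the one-carbon-homologated α-branched aldehyde; it is racemic, which does not matter because this carbon becomes an enamine carbon in step 6.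

Step 5
Reactants: 9 tert-butyl acetate
Product: 11 tert-butyl 3-hydroxypent-4-enoate (racemic), via lithium enolate 10 (not isolated)
Conditions: LiN(i-Pr)2, THF, −78 °C; acrolein, −78 °C; H2O
Reagents that add atoms: acrolein C=CC=O
Why: Aldol addition of the ester enolate to the aldehyde carbonyl of acrolein (1,2-addition at low temperature); the racemate suffices because both enantiomers give the same allyliridium intermediate in step 6.

Step 6
Reactants: 8 2-(4-isopropyl-2,3,5-trimethoxyphenyl)propanal (racemic); 11 tert-butyl 3-hydroxypent-4-enoate (racemic)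
Product: 14 (1S,2S)-2-ethenyl-6-isopropyl-5,7,8-trimethoxy-1-methyl-4-oxo-1,2,3,4-tetrahydronaphthalene-1-carbaldehyde, via allylated aldehyde ester 12 (not isolated), via aldehyde acid 13 (not isolated)
Conditions: [Ir(cod)Cl]2 (3 mol %), (R)-phosphoramidite–olefin ligand (12 mol %), 9-amino-9-deoxy-epi-quinine or 9-amino-9-deoxy-epi-quinidine (10 mol %, the pseudo-enantiomer that gives the drawn configuration at C4), Cl3CCO2H (0.5 equiv), ClCH2CH2Cl, 25 °C; then CF3CO2H, (CF3CO)2O, 0 °C → rt
Reagents that add atoms: none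
Why: Condensation of racemic 8 with the cinchona primary amine gives a tetrasubstituted enamine (the α-stereocentre is erased), while acid-assisted ionisation of either enantiomer of 11 at the ligated iridium gives one η3-allyl complex; C-attack of the enamine on the substituted allyl terminus, the branched selectivity inherent to iridium, forms the C3–C4 bond and hydrolysis returns the amine and aldehyde 12. The closest known reaction type is the stereodivergent iridium/amine dual-catalytic α-allylation of 2-arylpropanals with branched allylic alcohols, followed here in the same flask by a classical intramolecular Friedel–Crafts acylation. After tert-butyl cleavage by CF3CO2H, acid 13 is turned by (CF3CO)2O into a mixed anhydride whose carbonyl is attacked by C8a in a 6-exo-trig closure of ring B; C8a is the only free ring position and lies para to the C6 and ortho to the C8 methoxy group. C3 is set by the chiral ligand on iridium (which face of the allyl terminus is attacked) and C4 by the cinchona amine (which face of the enamine reacts); because the two catalysts act independently, the (3S,4S) pairing that places vinyl cis to methyl on ring B is selected by the combination of antipodes. The step needs branched rather than linear attack, C- rather than N-allylation and no later epimerisation: the quaternary aldehyde carbon of 12 has no α-hydrogen, C3 is not acidic, and 12 carries a single carboxyl function so the acylation is unambiguous.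

Step 7
Reactants: 14 (1S,2S)-2-ethenyl-6-isopropyl-5,7,8-trimethoxy-1-methyl-4-oxo-1,2,3,4-tetrahydronaphthalene-1-carbaldehyde
Product: 15 methyl (E)-3-[(1S,2S)-2-ethenyl-6-isopropyl-5,7,8-trimethoxy-1-methyl-4-oxo-1,2,3,4-tetrahydronaphthalen-1-yl]prop-2-enoate
Conditions: Ph3P=CHCO2Me, toluene, 90 °C
Reagents that add atoms: methyl (triphenylphosphoranylidene)acetate COC(=O)C=P(c1ccccc1)(c1ccccc1)c1ccccc1
Why: Wittig olefination with the stabilised ylide is chemoselective for the aldehyde over the hindered aryl ketone and should give the E-enoate; the neutral conditions leave both stereocentres untouched.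

Step 8
Reactants: 15 methyl (E)-3-[(1S,2S)-2-ethenyl-6-isopropyl-5,7,8-trimethoxy-1-methyl-4-oxo-1,2,3,4-tetrahydronaphthalen-1-yl]prop-2-enoate
Product: 16 methyl (E)-3-[(1S,2R)-2-acetyl-6-isopropyl-5,7,8-trimethoxy-1-methyl-4-oxo-1,2,3,4-tetrahydronaphthalen-1-yl]prop-2-enoate
Conditions: PdCl2 (10 mol %), CuCl, O2 (1 atm), DMF/H2O 7:1, rt
Reagents that add atoms: water O
Why: Wacker oxidation: Markovnikov oxypalladation of the monosubstituted vinyl group gives the methyl ketone while the electron-poor enoate is not attacked; room temperature is used so that C3, now α to a ketone, does not epimerise (the descriptor changes to R only because acetyl outranks C1 of the ring).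

Step 9
Reactants: 16 methyl (E)-3-[(1S,2R)-2-acetyl-6-isopropyl-5,7,8-trimethoxy-1-methyl-4-oxo-1,2,3,4-tetrahydronaphthalen-1-yl]prop-2-enoate
Product: 17 methyl 3-[(1S,2R)-2-acetyl-6-isopropyl-5,7,8-trimethoxy-1-methyl-4-oxo-1,2,3,4-tetrahydronaphthalen-1-yl]propanoate
Conditions: H2 (1 atm), 10 % Pd/C, EtOAc, rt
Reagents that add atoms: none
Why: Catalytic hydrogenation saturates the only C=C bond left, the enoate, which is why it is placed before the isopropenyl group is made; the neutral conditions do not touch C3.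

Step 10
Reactants: 17 methyl 3-[(1S,2R)-2-acetyl-6-isopropyl-5,7,8-trimethoxy-1-methyl-4-oxo-1,2,3,4-tetrahydronaphthalen-1-yl]propanoate
Product: 18 methyl 3-[(1S,2S)-6-isopropyl-5,7,8-trimethoxy-1-methyl-4-oxo-2-(prop-1-en-2-yl)-1,2,3,4-tetrahydronaphthalen-1-yl]propanoate
Conditions: Zn, CH2Br2, TiCl4, THF, 0 °C; then 17, CH2Cl2, 0 °C → rt
Reagents that add atoms: dibromomethane BrCBr
Why: Takai–Lombardo methylenation: the non-basic zinc/titanium methylene reagent converts the methyl ketone into the 1,1-disubstituted alkene without enolisation (no epimerisation at C3, no aldol of the 1,4-diketone), while the ester and the conjugated, peri-flanked aryl ketone should react more slowly.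

Step 11
Reactants: 18 methyl 3-[(1S,2S)-6-isopropyl-5,7,8-trimethoxy-1-methyl-4-oxo-2-(prop-1-en-2-yl)-1,2,3,4-tetrahydronaphthalen-1-yl]propanoate
Product: 19 3-[(1S,2S)-6-isopropyl-5,7,8-trimethoxy-1-methyl-4-oxo-2-(prop-1-en-2-yl)-1,2,3,4-tetrahydronaphthalen-1-yl]propanoic acid
Conditions: LiOH·H2O, THF/H2O, rt; then 1 M HCl
Reagents that add atoms: lithium hydroxide [Li+].[OH-]
Why: Saponification of the methyl ester; the quaternary C4 and the non-acidic C3 are not at risk.

Step 12
Reactants: 19 3-[(1S,2S)-6-isopropyl-5,7,8-trimethoxy-1-methyl-4-oxo-2-(prop-1-en-2-yl)-1,2,3,4-tetrahydronaphthalen-1-yl]propanoic acid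
Product: 21 3-[(1S,2S)-5,8-dihydroxy-6-isopropyl-7-methoxy-1-methyl-4-oxo-2-(prop-1-en-2-yl)-1,2,3,4-tetrahydronaphthalen-1-yl]propanoic acid (CNP0249049.1), via quinone 20 (not isolated)
Conditions: (NH4)2Ce(NO3)6, MeCN/H2O, 0 °C; then Na2S2O4, H2O/EtOAc, rt
Reagents that add atoms: water O
Why: Oxidative demethylation of the para-dimethoxy pair at C5/C8 should give the methoxy-p-quinone (the C6 methoxy group survives as a vinylogous ester), and dithionite reduction of this acylquinone gives the hydroquinone, which is the target.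

**Compound list**

1 | 1,2,4-trimethoxybenzene | COc1ccc(OC)c(OC)c1 | starting material
2 | (2,3,6-trimethoxyphenyl)lithium | [Li]c1c(OC)ccc(OC)c1OC | intermediate (not isolated)
3 | 2-(2,3,6-trimethoxyphenyl)propan-2-ol | COc1ccc(OC)c(OC)c1C(C)(C)O | intermediate
4 | 2-isopropyl-1,3,4-trimethoxybenzene | COc1ccc(OC)c(OC)c1C(C)C | intermediate
5 | (4-isopropyl-2,3,5-trimethoxyphenyl)lithium | [Li]c1cc(OC)c(C(C)C)c(OC)c1OC | intermediate (not isolated)
6 | 1-(4-isopropyl-2,3,5-trimethoxyphenyl)ethan-1-one | CC(=O)c1cc(OC)c(C(C)C)c(OC)c1OC | intermediate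
7 | 2-(4-isopropyl-2,3,5-trimethoxyphenyl)-1-methoxyprop-1-ene (E/Z mixture) | COC=C(C)c1cc(OC)c(C(C)C)c(OC)c1OC | intermediate (not isolated)
8 | 2-(4-isopropyl-2,3,5-trimethoxyphenyl)propanal (racemic) | CC(C=O)c1cc(OC)c(C(C)C)c(OC)c1OC | intermediate
9 | tert-butyl acetate | CC(=O)OC(C)(C)C | starting material
10 | lithium 1-tert-butoxyethen-1-olate (enolate of 9) | C=C(O[Li])OC(C)(C)C | intermediate (not isolated)
11 | tert-butyl 3-hydroxypent-4-enoate (racemic) | C=CC(O)CC(=O)OC(C)(C)C | intermediate
12 | tert-butyl (3S,4S)-3-ethenyl-4-(4-isopropyl-2,3,5-trimethoxyphenyl)-4-methyl-5-oxopentanoate | C=C[C@H](CC(=O)OC(C)(C)C)[C@](C)(C=O)c1cc(OC)c(C(C)C)c(OC)c1OC | intermediate (not isolated)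
13 | (3S,4S)-3-ethenyl-4-(4-isopropyl-2,3,5-trimethoxyphenyl)-4-methyl-5-oxopentanoic acid | C=C[C@H](CC(=O)O)[C@](C)(C=O)c1cc(OC)c(C(C)C)c(OC)c1OC | intermediate (not isolated)
14 | (1S,2S)-2-ethenyl-6-isopropyl-5,7,8-trimethoxy-1-methyl-4-oxo-1,2,3,4-tetrahydronaphthalene-1-carbaldehyde | C=C[C@@H]1CC(=O)c2c(OC)c(C(C)C)c(OC)c(OC)c2[C@@]1(C)C=O | intermediate
15 | methyl (E)-3-[(1S,2S)-2-ethenyl-6-isopropyl-5,7,8-trimethoxy-1-methyl-4-oxo-1,2,3,4-tetrahydronaphthalen-1-yl]prop-2-enoate | C=C[C@@H]1CC(=O)c2c(OC)c(C(C)C)c(OC)c(OC)c2[C@@]1(C)/C=C/C(=O)OC | intermediate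
16 | methyl (E)-3-[(1S,2R)-2-acetyl-6-isopropyl-5,7,8-trimethoxy-1-methyl-4-oxo-1,2,3,4-tetrahydronaphthalen-1-yl]prop-2-enoate | CC(=O)[C@@H]1CC(=O)c2c(OC)c(C(C)C)c(OC)c(OC)c2[C@@]1(C)/C=C/C(=O)OC | intermediate
17 | methyl 3-[(1S,2R)-2-acetyl-6-isopropyl-5,7,8-trimethoxy-1-methyl-4-oxo-1,2,3,4-tetrahydronaphthalen-1-yl]propanoate | CC(=O)[C@@H]1CC(=O)c2c(OC)c(C(C)C)c(OC)c(OC)c2[C@@]1(C)CCC(=O)OC | intermediate
18 | methyl 3-[(1S,2S)-6-isopropyl-5,7,8-trimethoxy-1-methyl-4-oxo-2-(prop-1-en-2-yl)-1,2,3,4-tetrahydronaphthalen-1-yl]propanoate | C=C(C)[C@@H]1CC(=O)c2c(OC)c(C(C)C)c(OC)c(OC)c2[C@@]1(C)CCC(=O)OC | intermediate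
19 | 3-[(1S,2S)-6-isopropyl-5,7,8-trimethoxy-1-methyl-4-oxo-2-(prop-1-en-2-yl)-1,2,3,4-tetrahydronaphthalen-1-yl]propanoic acid | C=C(C)[C@@H]1CC(=O)c2c(OC)c(C(C)C)c(OC)c(OC)c2[C@@]1(C)CCC(=O)O | intermediate
20 | 3-[(1S,2S)-6-isopropyl-7-methoxy-1-methyl-4,5,8-trioxo-2-(prop-1-en-2-yl)-1,2,3,4,5,8-hexahydronaphthalen-1-yl]propanoic acid | C=C(C)[C@@H]1CC(=O)C2=C(C(=O)C(OC)=C(C(C)C)C2=O)[C@@]1(C)CCC(=O)O | intermediate (not isolated)
21 | 3-[(1S,2S)-5,8-dihydroxy-6-isopropyl-7-methoxy-1-methyl-4-oxo-2-(prop-1-en-2-yl)-1,2,3,4-tetrahydronaphthalen-1-yl]propanoic acid | C=C(C)[C@@H]1CC(=O)c2c(O)c(C(C)C)c(OC)c(O)c2[C@@]1(C)CCC(=O)O | target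

**Step count**

Total: 12 steps. Longest linear sequence: 11 steps (steps 1–4 and 6–12).

**Steps most likely to fail**

Step 6. Ionisation of the aliphatic β-hydroxy ester at iridium may be slow and may compete with loss of water to the dienoate or with linear attack, so that the hindered C3–C4 bond forms in low yield or with eroded diastereocontrol. The fallback sets out from 8 and returns at 18. The same iridium/amine allylation (cinchona amine of the appropriate hand), but using the (S)-phosphoramidite–olefin ligand, is run with 2-methylpenta-1,4-dien-3-ol (from methacrolein and vinylmagnesium bromide), an alkenyl-activated carbinol that brings the isopropenyl group in directly, to give (2S,3S)-2-(4-isopropyl-2,3,5-trimethoxyphenyl)-2-methyl-3-(prop-1-en-2-yl)pent-4-enal F1. Wittig olefination with Ph3P=CHCO2Me gives methyl (2E,4S,5S)-4-(4-isopropyl-2,3,5-trimethoxyphenyl)-4-methyl-5-(prop-1-en-2-yl)hepta-2,6-dienoate F2. Conjugate reduction with [(Ph3P)CuH]6 and PhMe2SiH gives methyl (4S,5S)-4-(4-isopropyl-2,3,5-trimethoxyphenyl)-4-methyl-5-(prop-1-en-2-yl)hept-6-enoate F3. Hydroboration of the monosubstituted vinyl group with disiamylborane and oxidation with NaBO3 gives methyl (4S,5S)-7-hydroxy-4-(4-isopropyl-2,3,5-trimethoxyphenyl)-4-methyl-5-(prop-1-en-2-yl)heptanoate F4. Oxidation (Dess–Martin periodinane, then NaClO2) gives (3S,4S)-4-(4-isopropyl-2,3,5-trimethoxyphenyl)-7-methoxy-4-methyl-7-oxo-3-(prop-1-en-2-yl)heptanoic acid F5, and Friedel–Crafts acylation with (CF3CO)2O closes ring B to 18. Ring B is thus closed in a separate step and steps 8–10 are not needed.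

Step 8. Oxypalladation of the hindered vinyl group may be slow, and the acidic, chloride-containing medium may epimerise C3 once the ketone has formed or condense the 1,4-diketone. The fallback sets out from 15 and returns at 16. Markovnikov hydration without palladium by oxymercuration–demercuration (Hg(OAc)2, THF/H2O; then NaBH4, NaOH) gives methyl (E)-3-[(1S,2R)-2-(1-hydroxyethyl)-6-isopropyl-5,7,8-trimethoxy-1-methyl-4-oxo-1,2,3,4-tetrahydronaphthalen-1-yl]prop-2-enoate F6 as a mixture of carbinol epimers. Buffered oxidation (Dess–Martin periodinane, NaHCO3) then gives 16 and also returns to the ketone any C1 alcohol formed by the borohydride.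

Step 3. Lithiation may occur partly at H-6, ortho to the 1-methoxy group, which would put the side chain on the wrong ring carbon. The fallback sets out from 4 and returns at 6. The more nucleophilic C6 is first blocked by bromination (NBS, MeCN) to 1-bromo-3-isopropyl-2,4,5-trimethoxybenzene F7. Deprotonation of the only ring hydrogen left, ortho to bromine and methoxy, with lithium 2,2,6,6-tetramethylpiperidide at −78 °C and acylation with N-methoxy-N-methylacetamide give 1-(2-bromo-4-isopropyl-3,5,6-trimethoxyphenyl)ethan-1-one F8. Hydrogenolysis of the C–Br bond (H2, Pd/C, Et3N) returns ketone 6.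

**Further compounds**

F1 | step 6 | (2S,3S)-2-(4-isopropyl-2,3,5-trimethoxyphenyl)-2-methyl-3-(prop-1-en-2-yl)pent-4-enal | C=C(C)[C@H](C=C)[C@](C)(C=O)c1cc(OC)c(C(C)C)c(OC)c1OC
F2 | step 6 | methyl (2E,4S,5S)-4-(4-isopropyl-2,3,5-trimethoxyphenyl)-4-methyl-5-(prop-1-en-2-yl)hepta-2,6-dienoate | C=C(C)[C@H](C=C)[C@](C)(/C=C/C(=O)OC)c1cc(OC)c(C(C)C)c(OC)c1OC
F3 | step 6 | methyl (4S,5S)-4-(4-isopropyl-2,3,5-trimethoxyphenyl)-4-methyl-5-(prop-1-en-2-yl)hept-6-enoate | C=C(C)[C@H](C=C)[C@](C)(CCC(=O)OC)c1cc(OC)c(C(C)C)c(OC)c1OC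
F4 | step 6 | methyl (4S,5S)-7-hydroxy-4-(4-isopropyl-2,3,5-trimethoxyphenyl)-4-methyl-5-(prop-1-en-2-yl)heptanoate | C=C(C)[C@H](CCO)[C@](C)(CCC(=O)OC)c1cc(OC)c(C(C)C)c(OC)c1OC
F5 | step 6 | (3S,4S)-4-(4-isopropyl-2,3,5-trimethoxyphenyl)-7-methoxy-4-methyl-7-oxo-3-(prop-1-en-2-yl)heptanoic acid | C=C(C)[C@H](CC(=O)O)[C@](C)(CCC(=O)OC)c1cc(OC)c(C(C)C)c(OC)c1OC
F6 | step 8 | methyl (E)-3-[(1S,2R)-2-(1-hydroxyethyl)-6-isopropyl-5,7,8-trimethoxy-1-methyl-4-oxo-1,2,3,4-tetrahydronaphthalen-1-yl]prop-2-enoate (carbinol epimers) | CC(O)[C@@H]1CC(=O)c2c(OC)c(C(C)C)c(OC)c(OC)c2[C@@]1(C)/C=C/C(=O)OC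
F7 | step 3 | 1-bromo-3-isopropyl-2,4,5-trimethoxybenzene | COc1c(Br)cc(OC)c(OC)c1C(C)C
F8 | step 3 | 1-(2-bromo-4-isopropyl-3,5,6-trimethoxyphenyl)ethan-1-one | CC(=O)c1c(Br)c(OC)c(C(C)C)c(OC)c1OC
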